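**Retrosynthetic overview**
1. Target ⇒ open-chain C1 allylic bromide / C2 enal: cut C1–C2 and the lactone C–O; closed by a chromium-catalysed macrocyclising carbonyl allylation followed by lactonisation.
2. That seco chain ⇒ bis-silylated epoxy triene by functional-group changes: C1=C15 by cross-metathesis, C13 acetate by Mitsunobu inversion, C2 enal by MnO2.
3. Key cut at C6–C7 and the 7Z olefin ⇒ C2–C6 primary iodide + C7–C14/C1 (E)-alkenyl boronate: Zweifel olefination, a stepwise boron-to-carbon 1,2-shift of the C6 chain that fixes the Z geometry.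
4. Boronate ⇒ hex-1-en-5-yne, MeI, methacrolein, allyl acetate (methylboration, cross-metathesis, Ir allylation for C13, V epoxidation for C11/C12); iodide ⇒ (E)-3-methylpent-2-en-4-yn-1-ol.
5. Ring order: oxirane (step 7), then the 14-membered carbocycle and the γ-lactone (both in step 14).

Assumption: atom labels C1–C20 are the cembrane numbering of the target; the ligand enantiomer named in step 6 is that expected by analogy, and the mirror-image ligand is used if the facial sense proves opposite; in step 14 the ligand enantiomer that gives the (1S,2S) adduct is chosen by trial.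

**Route**

Step 1
Reactants: 1 (E)-3-methylpent-2-en-4-yn-1-ol
Product: 2 (E)-tert-butyldimethyl[(3-methylpent-2-en-4-yn-1-yl)oxy]silane
Conditions: TBSCl, imidazole, DMF, 0 °C to rt
Reagents that add atoms: tert-butyldimethylsilyl chloride, CC(C)(C)[Si](C)(C)Cl
Why: Standard silyl ether protection of the primary allylic alcohol masks O–C2 for the later organolithium step without touching the E-olefin.

Step 2
Reactants: 2 (E)-tert-butyldimethyl[(3-methylpent-2-en-4-yn-1-yl)oxy]silane
Product: 3 (E)-tert-butyldimethyl[(3-methylpenta-2,4-dien-1-yl)oxy]silane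
Conditions: H2 (1 atm), Pd/CaCO3 poisoned with Pb(OAc)2 (Lindlar catalyst), quinoline, hexane, rt
Reagents that add atoms: none
Why: Lindlar semi-hydrogenation stops a terminal conjugated alkyne at the alkene and leaves the trisubstituted E-olefin intact.

Step 3
Reactants: 3 (E)-tert-butyldimethyl[(3-methylpenta-2,4-dien-1-yl)oxy]silane
Product: 5 (E)-tert-butyl[(5-iodo-3-methylpent-2-en-1-yl)oxy]dimethylsilane, via alkyl-9-BBN adduct 4 (not isolated)
Conditions: 9-BBN, THF, 0 °C to rt; then NaOMe, I2, MeOH, 0 °C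
Reagents that add atoms: iodine, II; 9-borabicyclo[3.3.1]nonane, B1C2CCCC1CCC2 (boron stays in 4 only)
Why: Anti-Markovnikov hydroboration by 9-BBN is selective for the monosubstituted vinyl terminus of the diene, and Brown iodinolysis of the primary B–C bond gives the primary iodide in one pot.

Step 4
Reactants: 6 hex-1-en-5-yne
Product: 7 (E)-4,4,5,5-tetramethyl-2-(2-methylhexa-1,5-dien-1-yl)-1,3,2-dioxaborolane
Conditions: B2pin2, MeI, CuCl (5 mol%), Xantphos (6 mol%), NaOtBu, THF, rt
Reagents that add atoms: bis(pinacolato)diboron, CC1(C)OB(OC1(C)C)B1OC(C)(C)C(C)(C)O1; iodomethane, CI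
Why: Copper-catalysed carboboration (syn borylcupration with boron on the terminal carbon, then methylation of the alkenylcopper with retention) sets Me and B cis on C7=C8, and the isolated terminal alkene does not react.

Step 5
Reactants: 7 (E)-4,4,5,5-tetramethyl-2-(2-methylhexa-1,5-dien-1-yl)-1,3,2-dioxaborolane; 8 methacrolein
Product: 9 (2E,6E)-2,6-dimethyl-7-(4,4,5,5-tetramethyl-1,3,2-dioxaborolan-2-yl)hepta-2,6-dienal
Conditions: 8 (5 equiv), second-generation Hoveyda–Grubbs catalyst RuCl2(H2IMes)(=CH-C6H4-2-OiPr) (5 mol%), CH2Cl2, 40 °C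
Reagents that add atoms: none
Why: Olefin cross-metathesis of a monosubstituted alkene with excess methacrolein gives the thermodynamically favoured (E)-2-methyl-2-enal, while the trisubstituted alkenyl boronate is inert to the ruthenium carbene.

Step 6
Reactants: 9 (2E,6E)-2,6-dimethyl-7-(4,4,5,5-tetramethyl-1,3,2-dioxaborolan-2-yl)hepta-2,6-dienal; 10 allyl acetate
Product: 11 (4S,5E,9E)-5,9-dimethyl-10-(4,4,5,5-tetramethyl-1,3,2-dioxaborolan-2-yl)deca-1,5,9-trien-4-ol
Conditions: [Ir(cod)Cl]2 (2.5 mol%), (S)-Cl,MeO-BIPHEP (5 mol%), 4-chloro-3-nitrobenzoic acid (10 mol%), Cs2CO3 (20 mol%), i-PrOH (2 equiv), THF, 100 °C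
Reagents that add atoms: none
Why: Krische iridium-catalysed transfer-hydrogenative carbonyl allylation (allyl acetate as donor, propan-2-ol as reductant) adds allyl to the enal through a closed chair transition state under ligand control and sets C13 as S.

Step 7
Reactants: 11 (4S,5E,9E)-5,9-dimethyl-10-(4,4,5,5-tetramethyl-1,3,2-dioxaborolan-2-yl)deca-1,5,9-trien-4-ol
Product: 12 erythro epoxy alcohol (1S)-1-[(2S,3S)-2-methyl-3-[(3E)-3-methyl-4-(pinacolboryl)but-3-en-1-yl]oxiran-2-yl]but-3-en-1-ol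
Conditions: VO(acac)2 (3 mol%), t-BuOOH, CH2Cl2, 0 °C
Reagents that add atoms: tert-butyl hydroperoxide, CC(C)(C)OO
Why: Hydroxyl-directed vanadium-catalysed epoxidation reacts only at the allylic-alcohol olefin, and allylic 1,2-strain between the C12 methyl and the C13 substituent (H13 near the methyl in the transition state) gives the erythro epoxy alcohol with the C11/C12 configuration of the target.

Step 8
Reactants: 12 erythro epoxy alcohol
Product: 13 tert-butyldimethyl{[(1S)-1-[(2R,3S)-2-methyl-3-[(3E)-3-methyl-4-(pinacolboryl)but-3-en-1-yl]oxiran-2-yl]but-3-en-1-yl]oxy}silane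
Conditions: TBSOTf, 2,6-lutidine, CH2Cl2, −78 °C
Reagents that add atoms: tert-butyldimethylsilyl triflate, CC(C)(C)[Si](C)(C)OS(=O)(=O)C(F)(F)F
Why: Silyl ether formation protects the hindered secondary alcohol against the organolithium and blocks Payne rearrangement under the methoxide of the next step.

Step 9 (key step)
Reactants: 5 (E)-tert-butyl[(5-iodo-3-methylpent-2-en-1-yl)oxy]dimethylsilane; 13 silyl-protected epoxy alkenyl boronate
Product: 17 bis-TBS ether of the (3E,7Z)-epoxy triene chain, via alkyllithium 14 (not isolated), via lithium boronate complex 15 (not isolated), via iodo boronic ester 16 (not isolated)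
Conditions: 5, t-BuLi (2 equiv), Et2O, −78 °C; 13, THF, −78 °C; I2, THF, −78 °C; NaOMe, MeOH, −78 °C to rt
Reagents that add atoms: tert-butyllithium, [Li]C(C)(C)C (lithium stays in 14 and 15 only); iodine, II (iodine stays in 16 only)
Why: Zweifel olefination: the primary alkyllithium adds to boron, iodination of the alkenyl boronate complex triggers a stereospecific stepwise ionic 1,2-shift of C6 from boron to C7 anti to the forming C8–I bond, and methoxide-induced anti elimination of boron and iodide inverts the olefin geometry, so the E-boronate gives the C6–C7 bond and the 7Z trisubstituted alkene.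

Step 10
Reactants: 17 bis-TBS ether of the (3E,7Z)-epoxy triene chain
Product: 18 (2E,6Z)-9-[(2S,3S)-3-[(1S)-1-hydroxybut-3-en-1-yl]-3-methyloxiran-2-yl]-3,7-dimethylnona-2,6-dien-1-ol
Conditions: Bu4NF, AcOH, THF, 0 °C to rt
Reagents that add atoms: none
Why: Fluoride desilylation frees both alcohols, and the acetic acid buffer prevents Payne rearrangement or epoxide opening by the alkoxide.

Step 11
Reactants: 18 epoxy diol
Product: 19 (2E,6Z)-9-[(2S,3S)-3-[(1S)-1-hydroxybut-3-en-1-yl]-3-methyloxiran-2-yl]-3,7-dimethylnona-2,6-dienal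
Conditions: MnO2, CH2Cl2, rt
Reagents that add atoms: none
Why: MnO2 oxidises only the primary allylic alcohol to the E-enal, because the secondary epoxy alcohol is not allylic.

Step 12
Reactants: 19 epoxy hydroxy enal
Product: 20 (1R)-1-[(2R,3S)-3-[(3Z,7E)-3,7-dimethyl-9-oxonona-3,7-dien-1-yl]-2-methyloxiran-2-yl]but-3-en-1-yl acetate
Conditions: PPh3, DIAD, AcOH, toluene, 0 °C to rt
Reagents that add atoms: acetic acid, CC(=O)O
Why: Mitsunobu esterification displaces the C13 oxyphosphonium by acetate in an SN2 step that inverts C13 from S to R, turning the erythro epoxy alcohol into the threo epoxy acetate of the target.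

Step 13
Reactants: 20 threo epoxy acetate enal; 21 methyl 2-(bromomethyl)acrylate
Product: 22 methyl (2Z,5R)-5-acetoxy-2-(bromomethyl)-5-[(2R,3S)-3-[(3Z,7E)-3,7-dimethyl-9-oxonona-3,7-dien-1-yl]-2-methyloxiran-2-yl]pent-2-enoate
Conditions: 21 (4 equiv), second-generation Hoveyda–Grubbs catalyst RuCl2(H2IMes)(=CH-C6H4-2-OiPr) (10 mol%), CH2Cl2, 40 °C
Reagents that add atoms: none
Why: Cross-metathesis of the only monosubstituted olefin with the 1,1-disubstituted acrylate forms C1=C15 as the thermodynamic isomer with C14 anti to the ester (2Z), while the trisubstituted olefins and the enal are inert.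

Step 14
Reactants: 22 seco bromo-enoate aldehyde
Product: 25 (1S,2S,3E,7Z,11S,12R,13R)-13-acetoxy-11,12-epoxycembra-3,7,15(17)-trien-16,2-olide (CNP0146076.3), via TMS ether 23 (not isolated), via hydroxy ester 24 (not isolated)
Conditions: CrCl2 (15 mol%), the appropriate enantiomer of 3,6-di-tert-butyl-1,8-bis(4-isopropyl-4,5-dihydrooxazol-2-yl)-9H-carbazole (17 mol%), Et3N (30 mol%), Mn powder, Me3SiCl, THF, 25 °C, syringe-pump addition of 22 to 2 mM; then 1 M aq. citric acid, THF, rt
Reagents that add atoms: chlorotrimethylsilane, C[Si](C)(C)Cl (silicon stays in 23 only)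
Why: Proposed new method: a ligand-controlled chromium-catalysed macrocyclising 2-(methoxycarbonyl)allylation, in which divalent chromium inserts into the allylic C–Br bond, the allylchromium species (trivalent chromium) funnels by 1,3-metal shift to the primary σ-allyl isomer with C14 anti to the ester whichever olefin geometry is fed in, and this adds through a closed chair transition state to the tethered enal on the face set by the carbazole bis(oxazoline) ligand to form C1–C2 as the syn (1S,2S) adduct, Mn/Me3SiCl turn the metal over, and the syn hydroxy ester closes to the cis-fused lactone on acidic work-up; the closest known reactions are the intermolecular chromium/bis(oxazoline)-catalysed enantioselective 2-(alkoxycarbonyl)allylation–lactonisation of aldehydes and stoichiometric CrCl2-mediated Nozaki–Hiyama–Kishi macrocyclisations.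

**Compound list**

1 | (E)-3-methylpent-2-en-4-yn-1-ol | OC/C=C(\C)C#C | starting material
2 | (E)-tert-butyldimethyl[(3-methylpent-2-en-4-yn-1-yl)oxy]silane | CC(C)(C)[Si](C)(C)OC/C=C(\C)C#C | intermediate
3 | (E)-tert-butyldimethyl[(3-methylpenta-2,4-dien-1-yl)oxy]silane | CC(C)(C)[Si](C)(C)OC/C=C(\C)C=C | intermediate
4 | 9-[(E)-5-(tert-butyldimethylsilyloxy)-3-methylpent-3-en-1-yl]-9-borabicyclo[3.3.1]nonane | CC(C)(C)[Si](C)(C)OC/C=C(\C)CCB1C2CCCC1CCC2 | intermediate (not isolated)
5 | (E)-tert-butyl[(5-iodo-3-methylpent-2-en-1-yl)oxy]dimethylsilane | CC(C)(C)[Si](C)(C)OC/C=C(\C)CCI | intermediate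
6 | hex-1-en-5-yne | C=CCCC#C | starting material
7 | (E)-4,4,5,5-tetramethyl-2-(2-methylhexa-1,5-dien-1-yl)-1,3,2-dioxaborolane | CC1(C)OB(/C=C(\C)CCC=C)OC1(C)C | intermediate
8 | methacrolein (2-methylprop-2-enal) | CC(=C)C=O | starting material
9 | (2E,6E)-2,6-dimethyl-7-(4,4,5,5-tetramethyl-1,3,2-dioxaborolan-2-yl)hepta-2,6-dienal | CC1(C)OB(/C=C(\C)CC/C=C(\C)C=O)OC1(C)C | intermediate
10 | allyl acetate | CC(=O)OCC=C | starting material
11 | (4S,5E,9E)-5,9-dimethyl-10-(4,4,5,5-tetramethyl-1,3,2-dioxaborolan-2-yl)deca-1,5,9-trien-4-ol | CC1(C)OB(/C=C(\C)CC/C=C(\C)[C@@H](O)CC=C)OC1(C)C | intermediate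
12 | (1S)-1-[(2S,3S)-2-methyl-3-[(3E)-3-methyl-4-(4,4,5,5-tetramethyl-1,3,2-dioxaborolan-2-yl)but-3-en-1-yl]oxiran-2-yl]but-3-en-1-ol (erythro; trans-epoxide) | CC1(C)OB(/C=C(\C)CC[C@@H]2O[C@@]2(C)[C@@H](O)CC=C)OC1(C)C | intermediate
13 | tert-butyldimethyl{[(1S)-1-[(2R,3S)-2-methyl-3-[(3E)-3-methyl-4-(4,4,5,5-tetramethyl-1,3,2-dioxaborolan-2-yl)but-3-en-1-yl]oxiran-2-yl]but-3-en-1-yl]oxy}silane | CC1(C)OB(/C=C(\C)CC[C@@H]2O[C@@]2(C)[C@@H](O[Si](C)(C)C(C)(C)C)CC=C)OC1(C)C | intermediate
14 | [(E)-5-(tert-butyldimethylsilyloxy)-3-methylpent-3-en-1-yl]lithium | CC(C)(C)[Si](C)(C)OC/C=C(\C)CC[Li] | intermediate (not isolated)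
15 | lithium pinacolato boronate complex carrying the C6 alkyl chain of 14 and the (E)-alkenyl group of 13 on boron | [Li+].CC(C)(C)[Si](C)(C)OC/C=C(\C)CC[B-]1(OC(C)(C)C(C)(C)O1)/C=C(\C)CC[C@@H]2O[C@@]2(C)[C@@H](O[Si](C)(C)C(C)(C)C)CC=C | intermediate (not isolated)
16 | anti adduct: 8-iodo-7-(pinacolboryl) chain, (7S,8S) shown; the (7R,8R) adduct forms alongside and gives the same 17; other centres 11S,12R,13S | CC(C)(C)[Si](C)(C)OC/C=C(\C)CC[C@H](B1OC(C)(C)C(C)(C)O1)[C@@](C)(I)CC[C@@H]2O[C@@]2(C)[C@@H](O[Si](C)(C)C(C)(C)C)CC=C | intermediate (not isolated)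
17 | tert-butyl{[(2E,6Z)-9-[(2S,3R)-3-[(1S)-1-(tert-butyldimethylsilyloxy)but-3-en-1-yl]-3-methyloxiran-2-yl]-3,7-dimethylnona-2,6-dien-1-yl]oxy}dimethylsilane | CC(C)(C)[Si](C)(C)OC/C=C(\C)CC/C=C(/C)CC[C@@H]1O[C@@]1(C)[C@@H](O[Si](C)(C)C(C)(C)C)CC=C | intermediate
18 | (2E,6Z)-9-[(2S,3S)-3-[(1S)-1-hydroxybut-3-en-1-yl]-3-methyloxiran-2-yl]-3,7-dimethylnona-2,6-dien-1-ol | OC/C=C(\C)CC/C=C(/C)CC[C@@H]1O[C@@]1(C)[C@@H](O)CC=C | intermediate
19 | (2E,6Z)-9-[(2S,3S)-3-[(1S)-1-hydroxybut-3-en-1-yl]-3-methyloxiran-2-yl]-3,7-dimethylnona-2,6-dienal | O=C/C=C(\C)CC/C=C(/C)CC[C@@H]1O[C@@]1(C)[C@@H](O)CC=C | intermediate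
20 | (1R)-1-[(2R,3S)-3-[(3Z,7E)-3,7-dimethyl-9-oxonona-3,7-dien-1-yl]-2-methyloxiran-2-yl]but-3-en-1-yl acetate (threo) | O=C/C=C(\C)CC/C=C(/C)CC[C@@H]1O[C@@]1(C)[C@H](OC(C)=O)CC=C | intermediate
21 | methyl 2-(bromomethyl)acrylate | C=C(CBr)C(=O)OC | starting material
22 | methyl (2Z,5R)-5-acetoxy-2-(bromomethyl)-5-[(2R,3S)-3-[(3Z,7E)-3,7-dimethyl-9-oxonona-3,7-dien-1-yl]-2-methyloxiran-2-yl]pent-2-enoate | O=C/C=C(\C)CC/C=C(/C)CC[C@@H]1O[C@@]1(C)[C@H](OC(C)=O)C/C=C(\CBr)C(=O)OC | intermediate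
23 | methyl 2-[(1S,2S,3E,7Z,11S,12R,13R)-13-acetoxy-11,12-epoxy-4,8,12-trimethyl-2-(trimethylsilyloxy)cyclotetradeca-3,7-dien-1-yl]acrylate (cembrane labels) | C[Si](C)(C)O[C@H]1/C=C(\C)CC/C=C(/C)CC[C@@H]2O[C@@]2(C)[C@H](OC(C)=O)C[C@H]1C(=C)C(=O)OC | intermediate (not isolated)
24 | methyl 2-[(1S,2S,3E,7Z,11S,12R,13R)-13-acetoxy-11,12-epoxy-2-hydroxy-4,8,12-trimethylcyclotetradeca-3,7-dien-1-yl]acrylate (cembrane labels) | O[C@H]1/C=C(\C)CC/C=C(/C)CC[C@@H]2O[C@@]2(C)[C@H](OC(C)=O)C[C@H]1C(=C)C(=O)OC | intermediate (not isolated)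
25 | (1S,2S,3E,7Z,11S,12R,13R)-13-acetoxy-11,12-epoxycembra-3,7,15(17)-trien-16,2-olide (CNP0146076.3; cis-fused lactone) | C=C1C(=O)O[C@H]2/C=C(\C)CC/C=C(/C)CC[C@@H]3O[C@@]3(C)[C@H](OC(C)=O)C[C@@H]12 | target

**Step count and risks**

Total steps: 14. Longest linear sequence: 11 steps (6 to 25, steps 4–14); the other branch (1 to 5) is 3 steps.

Steps most likely to fail:

- Step 14 (the proposed new reaction; catalyst turnover, macrocyclisation against oligomerisation, and ligand control against the existing centres are all untested). Fallback, from 22 back to 25: 22 is borylated with B2pin2 and Pd2(dba)3 (zerovalent palladium, toluene, 50 °C; known borylation of 2-(alkoxycarbonyl)allyl electrophiles) to the allylboronate methyl (2E,5R)-5-acetoxy-5-[(2R,3S)-3-[(3Z,7E)-3,7-dimethyl-9-oxonona-3,7-dien-1-yl]-2-methyloxiran-2-yl]-2-[(pinacolboryl)methyl]pent-2-enoate F1. F1 is heated at 2 mM in toluene at 90 °C; the intramolecular carbonyl allylboration runs through a closed six-membered transition state that is known to give the syn adduct, hence the cis lactone, from this olefin geometry. Mild acidic work-up lactonises; 25 is separated from its C1/C2 diastereomer by chromatography.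

- Step 13 (cross-metathesis with an allylic bromide-bearing 1,1-disubstituted acrylate in a polyfunctional substrate). Fallback, from 20 back to 22: 20 is cross-metathesised with methyl 2-(hydroxymethyl)acrylate (same ruthenium catalyst) to the allylic alcohol methyl (2E,5R)-5-acetoxy-2-(hydroxymethyl)-5-[(2R,3S)-3-[(3Z,7E)-3,7-dimethyl-9-oxonona-3,7-dien-1-yl]-2-methyloxiran-2-yl]pent-2-enoate F2, and Appel bromination (CBr4, PPh3, CH2Cl2, 0 °C) of F2 gives 22.

- Step 12 (Mitsunobu displacement with acetic acid at a carbinol flanked by a fully substituted oxirane carbon). Fallback, from 19 back to 20: 19 is sulfonylated (ClCH2SO2Cl, pyridine, 0 °C) to the chloromethanesulfonate (1S)-1-[(2R,3S)-3-[(3Z,7E)-3,7-dimethyl-9-oxonona-3,7-dien-1-yl]-2-methyloxiran-2-yl]but-3-en-1-yl chloromethanesulfonate F3, which is displaced with CsOAc and 18-crown-6 in toluene at 60 °C (SN2 with inversion) to give 20.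

**Further compounds**

F1 | step 14 | methyl (2E,5R)-5-acetoxy-5-[(2R,3S)-3-[(3Z,7E)-3,7-dimethyl-9-oxonona-3,7-dien-1-yl]-2-methyloxiran-2-yl]-2-[(4,4,5,5-tetramethyl-1,3,2-dioxaborolan-2-yl)methyl]pent-2-enoate | O=C/C=C(\C)CC/C=C(/C)CC[C@@H]1O[C@@]1(C)[C@H](OC(C)=O)C/C=C(\CB2OC(C)(C)C(C)(C)O2)C(=O)OC
F2 | step 13 | methyl (2E,5R)-5-acetoxy-2-(hydroxymethyl)-5-[(2R,3S)-3-[(3Z,7E)-3,7-dimethyl-9-oxonona-3,7-dien-1-yl]-2-methyloxiran-2-yl]pent-2-enoate | O=C/C=C(\C)CC/C=C(/C)CC[C@@H]1O[C@@]1(C)[C@H](OC(C)=O)C/C=C(\CO)C(=O)OC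
F3 | step 12 | (1S)-1-[(2R,3S)-3-[(3Z,7E)-3,7-dimethyl-9-oxonona-3,7-dien-1-yl]-2-methyloxiran-2-yl]but-3-en-1-yl chloromethanesulfonate | O=C/C=C(\C)CC/C=C(/C)CC[C@@H]1O[C@@]1(C)[C@@H](OS(=O)(=O)CCl)CC=C
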